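The readings were generated by integration with made-up constants; the scatter is artificial.

Start from the product pair, target and isomer of the product A, and measure it against the even split, the symmetric zero of the scale. Take as the imbalance the target minus the isomer over their sum, which is one for pure target and zero for the even split.

common to all: starting material 0.0050 M

| charge | protic impurity | remark | time |
|---|---|---|---|
| midnight | 0.75 mM | run made earlier |  |
| winter | 3 mM | run made earlier |  |
| flask | 1.50 mM |  | 2.0 h |

| run | time / min | target / % | isomer of the product A / % |
|---|---|---|---|
| midnight | 20.0 | 54.7 | 8.4 |
| midnight | 40.0 | 51.1 | 14.0 |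
| midnight | 60.0 | 45.5 | 17.5 |
| midnight | 80.0 | 46.0 | 21.7 |
| midnight | 90.0 | 42.3 | 24.2 |
| midnight | 120 | 41.1 | 27.0 |
| winter | 10.0 | 26.7 | 2.0 |
| winter | 15.0 | 25.9 | 4.0 |
| winter | 25.0 | 22.3 | 6.2 |
| winter | 40.0 | 23.5 | 6.8 |
| winter | 80.0 | 22.8 | 9.4 |
| winter | 120 | 19.4 | 13.1 |

(each reading ± 1 percentage point)

* ratio of target to isomer of the product A at 0.80 s
* ratio of target to isomer of the product A at 1.0 min
* ratio of target to isomer of the product A at 2.0 h
* which of target and isomer of the product A there is more of at 2.0 h

- what was read earlier has a scatter of 1 percentage point, one standard deviation

Reach the ratio at 2.0 h by two roads. Read it first off the last readings: at 120 min the midnight run shows 1.52 and the winter run 1.48, with 0.75 mM and 3 mM of protic impurity, so expect about that value in the flask at 1.50 mM. Then set those readings aside and take the midnight run at 20.0 min and 60.0 min, where the imbalance reads 0.734 and 0.444; a steady decay towards the even split gives 55.3 min as the imbalance half-life, the time in which the imbalance falls by a factor of 2. Run that line back to a start of 0.943 and forward to 0.210 at 2.0 h, a ratio of 1.53, and trust this value, since the two roads used different readings.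

The roads part early, once a start must be chosen. Pin the imbalance at one at time zero, pass it through the last midnight reading, and the half-life is 52.8 min and the ratio at 1.0 min about 152; leave the start free and my ratio is 0.931 in imbalance, or 28.0, and about 34.0 at 0.80 s. The pinned line asks for 7.28 % of isomer at 20.0 min where 8.4 % was read, a gap close to the scatter of 1 percentage point, so these readings do not convict it; and the free start of 0.943 is no reading either, but a back-extrapolation from two readings through an assumed steady decay, as much an assumption as the pin. Commit to the free line loosely, then, as my own choice which the readings do not force, and picture the change as a slide from kinetic towards thermodynamic control.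

The forecast gives 11000, 148 and 1.5, with target ahead; its early figures lie far above mine, and it warns: “Early ratios are very uncertain”.

The flask gives 46.7, 29.9 and 1.54, with target ahead at 33.2 % against 21.5 %.

    starting material ⇌ target (K = 14.0, k = 0.0760 /s)
    starting material ⇌ isomer of the product A (K = 14.0, k = 0.00160 /s)
    starting material ⇌ third isomer (K = 1.10, k = 0.00960 /s)
    starting material + protic impurity → quenched substrate (k = 26.0 /M/s)
    target ⇌ isomer of the product B (K = 0.310, k = 0.0400 /s)

The equilibrium constant for target over that for isomer of the product A is 1.00, which is the even split taken as zero. With 55.3 min, the line from 0.943 reaches 0.210 at 2.0 h, and this flask stands at 0.213. The neighbour flask with 0.0020 M of starting material, holding 0.750 equiv of protic impurity, ends at a ratio of 1.25, an imbalance of 0.110, which from the same start of 0.943 means a half-life of 38.8 min, shorter than the 55.3 min of the line.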